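The central resorcinol ring (C1 and C3 carry OH, C2 is H, C4 and C6 carry the 4-hydroxybenzyl groups, C5 the 2-phenylethyl chain) is disconnected at C4–C5 and C1–C6. Its meta-dioxygenated segment C1–C4, benzyl group included, is the enol pattern of a γ-benzylated acetoacetate and is supplied as a 1-methoxy-1,3-bis(silyloxy)diene; C5 and C6 come from an aryl alkynyl ketone whose aroyl group is the masked C6 benzyl group. One thermal [4+2] cycloaddition with aromatising loss of methanol and silanol assembles the fully substituted ring, all five substituents in place. Deoxygenation of the diaryl ketone and O-demethylation then complete the synthesis.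

Key step: step 5

Remark: the target has no stereocentre and no other stereogenic element, so it is one achiral compound and the route needs no stereocontrol; the double-bond geometries of the silyl enol ether intermediates are inconsequential because those carbons end up in the aromatic ring.

Step 1
Reactants: 1 methyl acetoacetate; 2 4-methoxybenzyl chloride
Product: 4 methyl 5-(4-methoxyphenyl)-3-oxopentanoate, via dilithium dianion 3 (not isolated)
Conditions: LDA (2.3 equiv), THF, 0 °C; then 2, −78 °C → rt; aq. HCl work-up
Reagents that add atoms: none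
Why: γ-Alkylation of the acetoacetate dianion: the terminal carbanion is the more basic and more nucleophilic site and should react selectively with the reactive benzylic chloride in an SN2 alkylation.

Step 2
Reactants: 4 methyl 5-(4-methoxyphenyl)-3-oxopentanoate
Product: 5 methyl (2E)-5-(4-methoxyphenyl)-3-[(trimethylsilyl)oxy]pent-2-enoate
Conditions: TMSCl (1.5 equiv), Et3N (1.5 equiv), PhMe, rt, 48 h; filtered under Ar, used crude
Reagents that add atoms: chlorotrimethylsilane, C[Si](C)(C)Cl
Why: Silyl enol ether formation by amine-mediated O-silylation of the enolised β-keto ester; an E/Z mixture is equally usable because this double bond is shifted in the next step.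

Step 3
Reactants: 5 methyl (2E)-5-(4-methoxyphenyl)-3-[(trimethylsilyl)oxy]pent-2-enoate
Product: 7 (1Z,3Z)-1-methoxy-5-(4-methoxyphenyl)-1,3-bis[(trimethylsilyl)oxy]penta-1,3-diene, via lithium dienolate 6 (not isolated)
Conditions: LDA (1.5 equiv), THF, −78 °C; TMSCl (1.5 equiv), −78 °C → rt; hexane, filtration under Ar, used crude at once
Reagents that add atoms: chlorotrimethylsilane, C[Si](C)(C)Cl
Why: γ-Deprotonation of the β-silyloxy enoate gives the extended ester enolate, which is O-silylated to the ketene silyl acetal, the standard two-stage preparation of 4-substituted 1-alkoxy-1,3-bis(silyloxy)dienes.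

Step 4
Reactants: 8 4-phenyl-1-butyne; 9 4-methoxybenzoyl chloride
Product: 10 1-(4-methoxyphenyl)-5-phenylpent-2-yn-1-one
Conditions: PdCl2(PPh3)2 (2 mol%), CuI (4 mol%), Et3N (1.2 equiv), THF, rt, 1–2 h
Reagents that add atoms: none
Why: Acyl Sonogashira coupling (oxidative addition of the aroyl chloride, transmetalation from the copper acetylide, reductive elimination); the short reaction time and near-stoichiometric base should protect the base-sensitive propargylic ynone.

Step 5
Reactants: 7 (1Z,3Z)-1-methoxy-5-(4-methoxyphenyl)-1,3-bis[(trimethylsilyl)oxy]penta-1,3-diene; 10 1-(4-methoxyphenyl)-5-phenylpent-2-yn-1-one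
Product: 12 [4,6-dihydroxy-3-(4-methoxybenzyl)-2-(2-phenylethyl)phenyl](4-methoxyphenyl)methanone, via cyclohexadiene cycloadduct 11 (not isolated)
Conditions: 7 (2 equiv), PhMe, 100 °C, sealed tube, Ar, 16 h; then 1 M HCl, THF, rt
Reagents that add atoms: none
Why: Normal-electron-demand Diels–Alder reaction of an electron-rich 1-alkoxy-1,3-bis(silyloxy)diene with an acetylenic ketone, the known silyloxydiene/alkynone benzannulation: C4 of 7, the terminus with the largest HOMO coefficient, bonds to the β-carbon of 10 and the ketene-acetal carbon C1 to the α-carbon in a concerted but strongly asynchronous [4+2] process that gives 1,4-cyclohexadiene 11. The one six-membered ring is closed by this intermolecular cycloaddition; on acidic work-up the mixed ketal at C1 loses methanol and silanol to a dienone, the C3 silyl enol ether is cleaved, and enolisation of C4–H aromatises the ring to the free resorcinol without any oxidant. No stereocentre remains: the two sp3 centres of 11 (C1 and C4) form without control and are both erased on aromatisation. The step needs regioselectivity (benzyl-bearing C4 next to the phenethyl-bearing carbon, oxygenated C1 next to the aroyl-bearing carbon) and periselectivity ([4+2] across the triple bond and not carbonyl addition or a Michael/aldol path through C2); the first is secured by the matched polarisation of donor oxygens at C1/C3 against the aroyl acceptor, the second by working thermally without Lewis acid. The (3Z) geometry puts the C5 methylene on the outer side of the s-cis diene so that the benzyl group does not block the approach, and the excess of diene covers its thermal and hydrolytic losses.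

Step 6
Reactants: 12 [4,6-dihydroxy-3-(4-methoxybenzyl)-2-(2-phenylethyl)phenyl](4-methoxyphenyl)methanone
Product: 14 4,6-bis(4-methoxybenzyl)-5-(2-phenylethyl)benzene-1,3-diol, via diarylcarbinol 13 (not isolated)
Conditions: Et3SiH (6 equiv), TFA, CH2Cl2 (dilute), 0 °C → rt
Reagents that add atoms: none
Why: Ionic hydrogenation (silane/acid): hydride transfer to the protonated ketone gives carbinol 13, which ionises to a benzhydryl cation stabilised by the ortho/para hydroxyls and the para-methoxy group and takes up a second hydride; excess silane and dilution should suppress Friedel–Crafts capture of the cation.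

Step 7
Reactants: 14 4,6-bis(4-methoxybenzyl)-5-(2-phenylethyl)benzene-1,3-diol
Product: 16 4,6-bis(4-hydroxybenzyl)-5-(2-phenylethyl)benzene-1,3-diol, via tetrakis(dibromoboryl) ether 15 (not isolated)
Conditions: BBr3 (6 equiv), CH2Cl2, −78 → 0 °C; then H2O
Reagents that add atoms: none
Why: Lewis-acid O-demethylation of aryl methyl ethers (ether–borane complex, SN2 attack of bromide on methyl); excess reagent covers the two free phenols, the low temperature should avoid acid-induced migration of the C-benzyl groups, and hydrolysis of the aryl borates releases the tetraphenol.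

Compound list
1 | methyl acetoacetate (methyl 3-oxobutanoate) | COC(=O)CC(C)=O | starting material
2 | 4-methoxybenzyl chloride | COc1ccc(CCl)cc1 | starting material
3 | dilithium (1E)-1-methoxybuta-1,3-diene-1,3-bis(olate), the dianion of 1, drawn in its chelated form, not isolated | CO/C([O-])=C/C([O-])=C.[Li+].[Li+] | intermediate
4 | methyl 5-(4-methoxyphenyl)-3-oxopentanoate | COC(=O)CC(=O)CCc1ccc(OC)cc1 | intermediate
5 | methyl (2E)-5-(4-methoxyphenyl)-3-[(trimethylsilyl)oxy]pent-2-enoate (E drawn; E/Z mixture acceptable) | COC(=O)/C=C(\CCc1ccc(OC)cc1)O[Si](C)(C)C | intermediate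
6 | lithium (1E,3Z)-1-methoxy-5-(4-methoxyphenyl)-3-[(trimethylsilyl)oxy]penta-1,3-dien-1-olate, not isolated | CO/C([O-])=C/C(O[Si](C)(C)C)=C/Cc1ccc(OC)cc1.[Li+] | intermediate
7 | (1Z,3Z)-1-methoxy-5-(4-methoxyphenyl)-1,3-bis[(trimethylsilyl)oxy]penta-1,3-diene (expected major geometry) | CO/C(O[Si](C)(C)C)=C/C(O[Si](C)(C)C)=C/Cc1ccc(OC)cc1 | intermediate
8 | 4-phenyl-1-butyne (but-3-yn-1-ylbenzene) | C#CCCc1ccccc1 | starting material
9 | 4-methoxybenzoyl chloride | COc1ccc(cc1)C(Cl)=O | starting material
10 | 1-(4-methoxyphenyl)-5-phenylpent-2-yn-1-one | COc1ccc(cc1)C(=O)C#CCCc1ccccc1 | intermediate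
11 | [6-methoxy-3-(4-methoxybenzyl)-2-(2-phenylethyl)-4,6-bis(trimethylsilyloxy)cyclohexa-1,4-dien-1-yl](4-methoxyphenyl)methanone, racemic mixture of diastereomers at C3 and C6, not isolated | COC1(O[Si](C)(C)C)C=C(O[Si](C)(C)C)C(Cc2ccc(OC)cc2)C(CCc2ccccc2)=C1C(=O)c1ccc(OC)cc1 | intermediate
12 | [4,6-dihydroxy-3-(4-methoxybenzyl)-2-(2-phenylethyl)phenyl](4-methoxyphenyl)methanone | COc1ccc(cc1)C(=O)c1c(O)cc(O)c(Cc2ccc(OC)cc2)c1CCc1ccccc1 | intermediate
13 | 4-[hydroxy(4-methoxyphenyl)methyl]-6-(4-methoxybenzyl)-5-(2-phenylethyl)benzene-1,3-diol, racemic, not isolated | COc1ccc(cc1)C(O)c1c(O)cc(O)c(Cc2ccc(OC)cc2)c1CCc1ccccc1 | intermediate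
14 | 4,6-bis(4-methoxybenzyl)-5-(2-phenylethyl)benzene-1,3-diol | COc1ccc(Cc2c(O)cc(O)c(Cc3ccc(OC)cc3)c2CCc2ccccc2)cc1 | intermediate
15 | tetrakis(O-dibromoboryl) derivative of 16 (idealised composition of the aryl borate mixture before hydrolysis), not isolated | BrB(Br)Oc1ccc(Cc2c(OB(Br)Br)cc(OB(Br)Br)c(Cc3ccc(OB(Br)Br)cc3)c2CCc2ccccc2)cc1 | intermediate
16 | 4,6-bis(4-hydroxybenzyl)-5-(2-phenylethyl)benzene-1,3-diol (achiral) | Oc1ccc(Cc2c(O)cc(O)c(Cc3ccc(O)cc3)c2CCc2ccccc2)cc1 | target

Total step count: 7.
Longest linear sequence: 6 steps (steps 1, 2, 3, 5, 6, 7 from methyl acetoacetate); the ynone branch adds one step (step 4).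

Steps most likely to fail

Step 5. The two termini that must join first (C4 of the diene, carrying the benzyl group, and the β-carbon of the ynone, carrying the phenethyl chain) are both substituted. Bond formation may therefore be slow enough for desilylation or silyl migration of the diene, or a Michael/aldol pathway through C2, to take over. Fallback: the benzyl group is taken off the diene, and the fallback sets out from 10 and 9 and returns at 12. Commercial 1-methoxy-1,3-bis(trimethylsilyloxy)buta-1,3-diene (COC(O[Si](C)(C)C)=CC(=C)O[Si](C)(C)C), whose terminus is unsubstituted, would be heated with 10 under the same conditions. This should give, through the cycloadduct [6-methoxy-2-(2-phenylethyl)-4,6-bis(trimethylsilyloxy)cyclohexa-1,4-dien-1-yl](4-methoxyphenyl)methanone F1 (not isolated), the ketone [2,4-dihydroxy-6-(2-phenylethyl)phenyl](4-methoxyphenyl)methanone F2. Ionic hydrogenation (Et3SiH, TFA, CH2Cl2), through the carbinol 4-[hydroxy(4-methoxyphenyl)methyl]-5-(2-phenylethyl)benzene-1,3-diol F3 (not isolated), would give 4-(4-methoxybenzyl)-5-(2-phenylethyl)benzene-1,3-diol F4. Friedel–Crafts acylation of F4 with 9 (AlCl3, CH2Cl2/PhNO2, 0 °C → rt, or O-acylation followed by Fries rearrangement) at its only free position para to a hydroxyl would then deliver 12.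

Step 6. Hydride transfer to the hindered, hydrogen-bonded ketone may be slow, and the benzhydryl cation may instead alkylate the free C2 position of another resorcinol ring, leading to oligomers. Fallback: the deoxygenation is moved to basic conditions on a deactivated ring, setting out from 12 and returning at 14. Ethyl chloroformate/Et3N (THF, 0 °C) would convert 12 into diethyl 4-(4-methoxybenzoyl)-6-(4-methoxybenzyl)-5-(2-phenylethyl)-1,3-phenylene biscarbonate F5. NaBH4 in THF/H2O (0 °C → rt) then reduces the ketone, the ortho carbonate shifts to the benzylic oxygen and is eliminated, and a second hydride adds to the exocyclic double bond so formed. Aqueous NaOH removes the remaining carbonate to give 14. This is the known deoxygenation of ortho-acylphenols through their carbonates.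

Step 7. The Lewis acid and the HBr formed may cause cleavage or migration of the C-benzyl groups on the very electron-rich ring, or the free phenols may sequester the reagent and leave the cleavage incomplete. Fallback: the ether cleavage is taken out of the acid manifold altogether, setting out from 14 and returning at 16 with no new compound (F0). Sodium ethanethiolate in DMF at 130–150 °C under Ar effects nucleophilic SN2 demethylation; the substrate is present as a phenoxide, so no protonated arene or benzylic cation can arise.

Further compounds
F1 | step 5 | [6-methoxy-2-(2-phenylethyl)-4,6-bis(trimethylsilyloxy)cyclohexa-1,4-dien-1-yl](4-methoxyphenyl)methanone (racemic, not isolated) | COC1(O[Si](C)(C)C)C=C(O[Si](C)(C)C)CC(CCc2ccccc2)=C1C(=O)c1ccc(OC)cc1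
F2 | step 5 | [2,4-dihydroxy-6-(2-phenylethyl)phenyl](4-methoxyphenyl)methanone | COc1ccc(cc1)C(=O)c1c(O)cc(O)cc1CCc1ccccc1
F3 | step 5 | 4-[hydroxy(4-methoxyphenyl)methyl]-5-(2-phenylethyl)benzene-1,3-diol (racemic, not isolated) | COc1ccc(cc1)C(O)c1c(O)cc(O)cc1CCc1ccccc1
F4 | step 5 | 4-(4-methoxybenzyl)-5-(2-phenylethyl)benzene-1,3-diol | COc1ccc(Cc2c(O)cc(O)cc2CCc2ccccc2)cc1
F5 | step 6 | diethyl 4-(4-methoxybenzoyl)-6-(4-methoxybenzyl)-5-(2-phenylethyl)-1,3-phenylene biscarbonate | CCOC(=O)Oc1cc(OC(=O)OCC)c(C(=O)c2ccc(OC)cc2)c(CCc2ccccc2)c1Cc1ccc(OC)cc1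
F0 | step 7 | none | none
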